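**Plan**
- Ring numbering: C1(=O), C2(OH), C3(C16H33), C4(=O), C5(OH), C6(H). The retrosynthesis first takes the two O–H groups back to O-alkyl groups (a 2,5-dialkoxyquinone and its hydroquinone). It then cuts C4–C5 of the six-membered ring (6π closure of a dienylketene), re-forms a transannular C1–C4 σ-bond that is not in the target (a cyclobutenone), and cuts C1–C6 (vinyl anion to ketone) and C3–chain (Grignard reagent to squarate).
- Enabling feature: C1(=O)–C2(O)=C3(alkyl)–C4(=O) is a squaric-acid C4 unit whose para carbons C1 and C4 can be tied together in a four-membered ring. C5(O)=C6(H) is a β-alkoxyvinyl unit.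
- Forward: C16 chain onto diisopropyl squarate, acid hydrolysis to the alkyl(alkoxy)cyclobutenedione, regioselective addition of (Z)-2-ethoxyvinyllithium, thermal ring expansion (closes the only ring of the target), oxidation, hydrolysis of both alkoxy groups.
- Stereochemistry: the target has no stereogenic element. The carbinol centres made on the way are racemic and are flattened in the ring expansion.

Key step: step 4

Remark: the target is achiral (planar quinone ring, unbranched chain), so "single enantiomer" places no demand on the route; the SMILES is taken as one tautomer of 3-hexadecyl-2,5-dihydroxy-1,4-benzoquinone.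

**Step 1**
Reactants: 1 1-bromohexadecane; 2 diisopropyl squarate (3,4-bis(propan-2-yloxy)cyclobut-3-ene-1,2-dione)
Product: 4 4-hexadecyl-4-hydroxy-2,3-bis(propan-2-yloxy)cyclobut-2-en-1-one (racemic), via hexadecylmagnesium bromide 3 (not isolated)
Conditions: 1, Mg, I2 (cat.), THF, reflux; then added to 2, THF, –78 → –40 °C; sat. aq. NH4Cl
Reagents that add atoms: none
Why: Grignard formation followed by 1,2-carbonyl addition to one squarate carbonyl should stop at mono-addition, because the resulting alkoxide sits next to a deactivated vinylogous ester carbonyl; the new carbinol centre is racemic and is removed in step 2.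

**Step 2**
Reactants: 4 4-hexadecyl-4-hydroxy-2,3-bis(propan-2-yloxy)cyclobut-2-en-1-one
Product: 5 3-hexadecyl-4-(propan-2-yloxy)cyclobut-3-ene-1,2-dione
Conditions: conc. HCl (cat.), CH2Cl2, rt
Reagents that add atoms: none
Why: Acid-catalysed ionization of the tertiary allylic hydroxyl to the dialkoxy-stabilized cyclobutenyl cation, return of the released water at the distal alkoxy carbon and collapse of the hemiketal with loss of propan-2-ol is the standard hydrolysis (1,3-carbonyl transposition) of squarate adducts to 3-alkyl-4-alkoxycyclobutenediones.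

**Step 3**
Reactants: 5 3-hexadecyl-4-(propan-2-yloxy)cyclobut-3-ene-1,2-dione; 6 (Z)-1-bromo-2-ethoxyethene
Product: 8 4-[(Z)-2-ethoxyethenyl]-2-hexadecyl-4-hydroxy-3-(propan-2-yloxy)cyclobut-2-en-1-one (racemic), via (Z)-2-ethoxyvinyllithium 7 (not isolated)
Conditions: 6, n-BuLi, THF, –78 °C; then 5, THF, –78 °C; H2O quench at –78 °C, base-washed glassware, Et3N-deactivated silica
Reagents that add atoms: none
Why: Bromine–lithium exchange gives the O–Li-chelated, configurationally stable (Z)-β-ethoxyvinyllithium, which should add 1,2 to the more electrophilic ketone carbonyl (the one next to the isopropoxy carbon, the other being a vinylogous ester), creating a racemic carbinol centre that is flattened in step 4.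

**Step 4**
Reactants: 8 4-[(Z)-2-ethoxyethenyl]-2-hexadecyl-4-hydroxy-3-(propan-2-yloxy)cyclobut-2-en-1-one
Product: 11 5-ethoxy-3-hexadecyl-2-(propan-2-yloxy)benzene-1,4-diol, via dienylketene 9 (not isolated), via cyclohexa-2,4-dienone 10 (not isolated)
Conditions: degassed toluene (0.02 M), 110 °C, Ar (p-xylene, 138 °C if slow)
Reagents that add atoms: none
Why: Heating should open the cyclobutenone by 4π-conrotatory cleavage of the C(=O)–C(OH) σ-bond, the donor hydroxyl rotating outward so that the ethoxyvinyl group turns inward and gives the (3Z)-dienylketene 9. A 6π-disrotatory electrocyclization between the ketene carbon and the ethoxy-bearing vinyl terminus then closes the six-membered carbocycle (6π electrocyclic mode, new bond C4–C5 of the target ring) to dienone 10, whose enolization gives the aromatic hydroquinone. The closest known reaction type is the thermal ring expansion of 4-alkenyl-4-hydroxycyclobutenones to hydroquinones (Moore–Liebeskind type). No lasting stereocentre is formed, since the transient CH(OEt) carbon of 10 becomes sp2 on tautomerization. The step needs torquoselectivity (hydroxyl outward, otherwise the ketene is trapped as a butenolide), which the strongly donating OH group secures, and the substitution pattern is fixed by connectivity, each ring carbon being assigned in steps 1–3. Loss of ethanol from 10 in place of enolization is disfavoured in a neutral, non-polar, aprotic medium, and dilution suppresses ketene dimerization.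

**Step 5**
Reactants: 11 5-ethoxy-3-hexadecyl-2-(propan-2-yloxy)benzene-1,4-diol
Product: 12 5-ethoxy-3-hexadecyl-2-(propan-2-yloxy)cyclohexa-2,5-diene-1,4-dione
Conditions: Ag2O, Na2SO4, Et2O, rt
Reagents that add atoms: none
Why: Hydroquinone-to-quinone oxidation of an electron-rich dialkoxyhydroquinone by Ag2O should proceed under neutral conditions that leave both alkoxy groups untouched.

**Step 6**
Reactants: 12 5-ethoxy-3-hexadecyl-2-(propan-2-yloxy)cyclohexa-2,5-diene-1,4-dione
Product: 13 3-hexadecyl-2,5-dihydroxycyclohexa-2,5-diene-1,4-dione (target)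
Conditions: 2 M aq. NaOH (excess), 1,4-dioxane, 50 °C, N2; then 2 M HCl, 0 °C
Reagents that add atoms: sodium hydroxide, [Na+].[OH-] (supplies both hydroxyl oxygens)
Why: Both alkoxy groups are vinylogous esters of the quinone carbonyls and should be replaced by hydroxide through conjugate addition–elimination (vinylogous saponification), the resulting dianion resisting further attack until acidification releases the dihydroxyquinone.

**Compound list**
1 | 1-bromohexadecane | CCCCCCCCCCCCCCCCBr | starting material
2 | diisopropyl squarate (3,4-bis(propan-2-yloxy)cyclobut-3-ene-1,2-dione) | CC(C)OC1=C(OC(C)C)C(=O)C1=O | starting material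
3 | hexadecylmagnesium bromide | CCCCCCCCCCCCCCCC[Mg]Br | intermediate
4 | 4-hexadecyl-4-hydroxy-2,3-bis(propan-2-yloxy)cyclobut-2-en-1-one (racemic) | CCCCCCCCCCCCCCCCC1(O)C(OC(C)C)=C(OC(C)C)C1=O | intermediate
5 | 3-hexadecyl-4-(propan-2-yloxy)cyclobut-3-ene-1,2-dione | CCCCCCCCCCCCCCCCC1=C(OC(C)C)C(=O)C1=O | intermediate
6 | (Z)-1-bromo-2-ethoxyethene | CCO/C=C\Br | starting material
7 | (Z)-2-ethoxyvinyllithium | CCO/C=C\[Li] | intermediate
8 | 4-[(Z)-2-ethoxyethenyl]-2-hexadecyl-4-hydroxy-3-(propan-2-yloxy)cyclobut-2-en-1-one (racemic) | CCCCCCCCCCCCCCCCC1=C(OC(C)C)C(O)(/C=C\OCC)C1=O | intermediate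
9 | (3Z,5Z)-6-ethoxy-2-hexadecyl-4-hydroxy-3-(propan-2-yloxy)hexa-1,3,5-trien-1-one (dienylketene) | O=C=C(CCCCCCCCCCCCCCCC)/C(OC(C)C)=C(O)\C=C/OCC | intermediate
10 | 6-ethoxy-2-hexadecyl-4-hydroxy-3-(propan-2-yloxy)cyclohexa-2,4-dien-1-one (racemic, transient) | O=C1C(OCC)C=C(O)C(OC(C)C)=C1CCCCCCCCCCCCCCCC | intermediate
11 | 5-ethoxy-3-hexadecyl-2-(propan-2-yloxy)benzene-1,4-diol | CCCCCCCCCCCCCCCCc1c(O)c(OCC)cc(O)c1OC(C)C | intermediate
12 | 5-ethoxy-3-hexadecyl-2-(propan-2-yloxy)cyclohexa-2,5-diene-1,4-dione | CCCCCCCCCCCCCCCCC1=C(OC(C)C)C(=O)C=C(OCC)C1=O | intermediate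
13 | 3-hexadecyl-2,5-dihydroxycyclohexa-2,5-diene-1,4-dione | CCCCCCCCCCCCCCCCC1=C(O)C(=O)C=C(O)C1=O | target

**Step count and risks**
Total step count: 6. Longest linear sequence: 6 steps (1 or 2 → 13).

Steps most likely to fail:

1. Step 4. The ketene may be captured by the hydroxyl if torquoselectivity erodes. The 6π closure may be slow because the ethoxy group sits on the inside of the triene terminus. Ethanol may be lost from the dienone in competition with enolization, which would give a ring lacking the C5 oxygen. Fallback, setting out from 5 and coming back at 12: the ring is closed through an alkyne instead of an alkene and the C5 oxygen is added afterwards. Addition of ethynylmagnesium bromide (THF, –78 °C) to 5 should give 4-ethynyl-2-hexadecyl-4-hydroxy-3-(propan-2-yloxy)cyclobut-2-en-1-one F1. Thermal rearrangement of this 4-alkynyl-4-hydroxycyclobutenone (toluene or p-xylene, reflux; ring opening, closure to the six-membered diradical, hydrogen transfer from OH) should give 2-hexadecyl-3-(propan-2-yloxy)cyclohexa-2,5-diene-1,4-dione F2. Oxidative ethoxylation (EtOH, ZnCl2, air) should occur at the ring CH that is β to the carbonyl not deactivated by the isopropoxy group, which is the position required for 12.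

2. Step 3. The lithium reagent may undergo β-elimination to ethoxide and acetylene on warming. It may attack the vinylogous-ester carbonyl or displace isopropoxide by 1,4-addition. The β-ethoxyvinyl carbinol may ionize under acid during work-up and collapse to an enal. Fallback, setting out from 5 and coming back at 8: the two-carbon unit is introduced as a robust acetylide and the Z-alkene is made by reduction. Lithium ethoxyacetylide (ethoxyethyne, n-BuLi, THF, –78 °C) should add to the same carbonyl of 5 to give 4-(ethoxyethynyl)-2-hexadecyl-4-hydroxy-3-(propan-2-yloxy)cyclobut-2-en-1-one F3, which is kept cold. Lindlar semihydrogenation (H2, Pd/CaCO3–Pb, quinoline, EtOAc, rt) should deliver the (Z)-ethoxyvinyl carbinol 8 without touching the tetrasubstituted ring alkene.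

3. Step 6. Addition–elimination may be incomplete at the isopropoxy carbon flanked by the C16 chain. Hydroxide may attack the free ring CH, or the dianion may degrade oxidatively in the presence of air. Fallback, setting out from 11 and coming back at 13: the ethers are cleaved at the arene oxidation level by a Lewis acid instead of at the quinone level by a nucleophile. BBr3 (excess, CH2Cl2, –78 °C → rt, aqueous work-up) should convert 11 into 3-hexadecylbenzene-1,2,4,5-tetrol F4, which should autoxidize on stirring under air or O2 in a buffered two-phase mixture to the dihydroxyquinone 13.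

**Further compounds**
F1 | step 4 | 4-ethynyl-2-hexadecyl-4-hydroxy-3-(propan-2-yloxy)cyclobut-2-en-1-one | CCCCCCCCCCCCCCCCC1=C(OC(C)C)C(O)(C#C)C1=O
F2 | step 4 | 2-hexadecyl-3-(propan-2-yloxy)cyclohexa-2,5-diene-1,4-dione | CCCCCCCCCCCCCCCCC1=C(OC(C)C)C(=O)C=CC1=O
F3 | step 3 | 4-(ethoxyethynyl)-2-hexadecyl-4-hydroxy-3-(propan-2-yloxy)cyclobut-2-en-1-one | CCCCCCCCCCCCCCCCC1=C(OC(C)C)C(O)(C#COCC)C1=O
F4 | step 6 | 3-hexadecylbenzene-1,2,4,5-tetrol | CCCCCCCCCCCCCCCCc1c(O)c(O)cc(O)c1O
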